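**Retrosynthetic overview**
1. Feature: the ring O1–C2(=O)–C3(Me)=C4(O)–C5(=C6) carries the carbon and oxygen pattern of a squaric acid derivative (C2, C3 with its methyl, C4 with its oxygen, C5 in order). The furanone is therefore made by oxidative four-to-five ring expansion of a cyclobutenol, and C7, next to C6, never sits α to a carbonyl group.
2. Target 33 ⇐ O-demethylation of methyl tetronate 32 ⇐ B-alkyl Suzuki coupling at C10–C11 between the 9-BBN adduct of alkene 15 (C1–C10) and (E)-alkenyl iodide 30 (C11–C18 with the furan).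
3. 15 ⇐ Pb(OAc)4 ring expansion of hydroxycyclobutenone 12 ⇐ dione 10 (dimethyl squarate, MeLi) plus the alkyllithium from iodide 6 (auxiliary-controlled allylation sets C7).
4. 30 ⇐ (R)-linalool, which supplies the C15 carbinol: ozonolysis, alkyne homologation and methylation build C11–C12; hydroboration and a copper-catalysed coupling with a 3-furylmethyl Grignard reagent build C17–C18; hydrozirconation–iodination sets the E iodide.
5. Ring order: the furan is bought as furan-3-ylmethanol; the furanone is the only ring formed (step 6), and the squarate cyclobutene is consumed there.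

Key step: step 6

Remark on the chemistry: the C15 hydroxyl is carried unprotected from (R)-linalool to the target. Its descriptor changes from R to S at step 13 only because the ranking of its two carbon arms changes; no bond to C15 is broken.

**Route**

Step 1
Reactants: 1 (R)-4-benzyl-3-propionyloxazolidin-2-one; 2 allyl iodide
Product: 4 (R)-4-benzyl-3-[(S)-2-methylpent-4-enoyl]oxazolidin-2-one, via sodium enolate 3 (not isolated)
Conditions: NaN(SiMe3)2, THF, −78 °C; then 2, −78 → −40 °C
Reagents that add atoms: none
Why: Evans asymmetric alkylation, in which the chelated (Z)-sodium enolate 3 should be allylated on the face opposite the C4 benzyl group of the auxiliary, setting the future C7 centre (S in 4).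

Step 2
Reactants: 4 (R)-4-benzyl-3-[(S)-2-methylpent-4-enoyl]oxazolidin-2-one
Product: 5 (S)-2-methylpent-4-en-1-ol
Conditions: LiBH4, H2O (1 equiv), Et2O, 0 °C
Reagents that add atoms: none
Why: Hydride reduction of the exocyclic imide carbonyl (reductive removal of the Evans auxiliary) should release the primary alcohol without touching the α-stereocentre and return the oxazolidinone.

Step 3
Reactants: 5 (S)-2-methylpent-4-en-1-ol
Product: 6 (S)-5-iodo-4-methylpent-1-ene
Conditions: I2, PPh3, imidazole, CH2Cl2, 0 °C → rt
Reagents that add atoms: iodine, II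
Why: Appel-type iodination (Garegg–Samuelsson conditions) replaces the primary hydroxyl by SN2 displacement of the alkoxyphosphonium ion one carbon away from the stereocentre, which is therefore untouched.

Step 4
Reactants: 7 dimethyl squarate
Product: 10 3-methoxy-4-methylcyclobut-3-ene-1,2-dione, via lithium alkoxide 8 (not isolated), via trifluoroacetate ester 9 (not isolated)
Conditions: MeLi, THF, −78 °C; (CF3CO)2O, −78 °C; H2O, → rt
Reagents that add atoms: methyllithium, [Li]C; water, O
Why: 1,2-Addition of MeLi to one squarate ketone, trifluoroacetylation of alkoxide 8 and hydrolytic 1,3-transposition (ionisation of 9 to a methoxy-stabilised cyclobutenyl cation, capture by water at the ketal-type carbon, loss of methanol) is the standard way from squarate esters to 3-alkoxy-4-alkylcyclobutenediones and installs the future C3 methyl group.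

Step 5
Reactants: 6 (S)-5-iodo-4-methylpent-1-ene; 10 3-methoxy-4-methylcyclobut-3-ene-1,2-dione
Product: 12 4-hydroxy-3-methoxy-2-methyl-4-[(S)-2-methylpent-4-en-1-yl]cyclobut-2-en-1-one (both epimers at the carbinol carbon), via alkyllithium 11 (not isolated)
Conditions: 6, t-BuLi (2 equiv), Et2O/pentane, −78 °C; then cannulated into 10, THF, −78 °C; aq NH4Cl
Reagents that add atoms: none
Why: Lithium–iodine exchange gives primary alkyllithium 11, which should add 1,2 to the ketone-like carbonyl flanking the methoxy-bearing carbon because the other carbonyl is deactivated as a vinylogous ester, and the new carbinol centre may form as both epimers since it becomes sp2 in step 6.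

Step 6
Reactants: 12 4-hydroxy-3-methoxy-2-methyl-4-[(S)-2-methylpent-4-en-1-yl]cyclobut-2-en-1-one
Product: 15 (Z)-4-methoxy-3-methyl-5-[(S)-2-methylpent-4-enylidene]furan-2(5H)-one, via lead alkoxide 13 (not isolated), via acetoxyfuranone 14 (not isolated)
Conditions: Pb(OAc)4, toluene, rt; then DBU, 0 °C
Reagents that add atoms: none
Why: The tertiary hydroxyl of 12 exchanges with an acetate of Pb(OAc)4 to give tetravalent lead alkoxide 13, and homolysis of its O–Pb bond with β-scission of the strained carbinol–carbonyl bond (C5–C2, preferred over C5–C4 and C5–C6 because only it releases a conjugated acyl radical) leaves a C5 ketone and a C2 acyl radical that is oxidised to the acylium ion while the metal ends as divalent lead. The C5 ketone oxygen then adds to the acylium carbon (5-exo-dig), which forms the O1–C2 bond and closes the furanone, and the resulting 2-oxofuranylium ion, an oxocarbenium ion held by O1, is captured by acetate at C5 to give 14. The closest known reaction type is the Pb(OAc)4-mediated oxidative ring expansion of squarate-derived 4-hydroxycyclobutenones to 5-acetoxy- and 5-ylidene-furan-2(5H)-ones. Loss of acetic acid across C5–C6, the only neighbour of C5 that carries hydrogen, gives the ylidene, and the Z geometry (C7 syn to O1, away from the C4 methoxy group) is expected as the thermodynamic outcome because the E isomer suffers allylic strain against that methoxy group. No stereocentre is created, both carbinol epimers of 12 converge, and C7 keeps its configuration because it is never α to a carbonyl group. The step needs chemoselectivity over the terminal alkene, secured by the much faster ligand exchange and fragmentation of the strained tertiary cyclobutenol at room temperature, and the furan is kept out of the oxidation by running it on the C1–C10 fragment.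

Step 7
Reactants: 16 (R)-linalool
Product: 18 (5R)-5-ethenyl-5-methyloxolan-2-ol (lactol of (R)-4-hydroxy-4-methylhex-5-enal; both anomers), via ozonide 17 (not isolated)
Conditions: O3 (metered to the Sudan red 7B end-point), CH2Cl2, −78 °C; then PPh3, −78 °C → rt
Reagents that add atoms: ozone, [O-][O+]=O
Why: Ozonolysis is chemoselective for the electron-rich trisubstituted alkene over the monosubstituted vinyl group when ozone is metered against the dye, and after reduction of the peroxide the γ-hydroxy aldehyde closes to lactol 18 with the carbinol centre untouched.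

Step 8
Reactants: 18 (5R)-5-ethenyl-5-methyloxolan-2-ol
Product: 19 (R)-3-methylhept-1-en-6-yn-3-ol
Conditions: dimethyl (1-diazo-2-oxopropyl)phosphonate, K2CO3, MeOH, 0 °C → rt
Reagents that add atoms: dimethyl (1-diazo-2-oxopropyl)phosphonate, CC(=O)C(=[N+]=[N-])P(=O)(OC)OC
Why: Seyferth–Gilbert homologation under Ohira–Bestmann conditions converts the aldehyde, present in equilibrium with the lactol, into the terminal alkyne (C11) through an alkylidene carbene and 1,2-hydrogen shift, and the mild carbonate base leaves the tertiary allylic alcohol alone.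

Step 9
Reactants: 19 (R)-3-methylhept-1-en-6-yn-3-ol
Product: 21 (R)-3-methyloct-1-en-6-yn-3-ol, via dilithio alkoxide acetylide 20 (not isolated)
Conditions: n-BuLi (2.1 equiv), THF, −78 → 0 °C; MeI (1.05 equiv), −78 °C → rt; aq NH4Cl
Reagents that add atoms: iodomethane, CI
Why: Double deprotonation gives dianion 20, whose acetylide carbon is alkylated by MeI far faster than the hindered tertiary lithium alkoxide (alkylation of a lithium acetylide), so one equivalent of MeI should install the C11 methyl group.

Step 10
Reactants: 21 (R)-3-methyloct-1-en-6-yn-3-ol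
Product: 23 (R)-3-methyloct-6-yne-1,3-diol, via alkylborane 22 (not isolated)
Conditions: 9-BBN (1.6 equiv), THF, 0 °C → rt; then NaOH, H2O2, 0 °C
Reagents that add atoms: hydrogen peroxide, OO
Why: Brown hydroboration with 9-BBN is anti-Markovnikov and much faster at a monosubstituted alkene than at an internal alkyne, and alkaline peroxide oxidation of the C–B bond then gives the primary alcohol at C17.

Step 11
Reactants: 23 (R)-3-methyloct-6-yne-1,3-diol
Product: 24 (R)-3-hydroxy-3-methyloct-6-yn-1-yl 4-methylbenzenesulfonate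
Conditions: TsCl, Et3N, DMAP (cat.), CH2Cl2, 0 °C
Reagents that add atoms: 4-toluenesulfonyl chloride, Cc1ccc(cc1)S(Cl)(=O)=O
Why: Sulfonylation discriminates the primary from the tertiary hydroxyl on steric grounds, so the 1,3-diol should be converted selectively into the primary tosylate.

Step 12
Reactants: 25 furan-3-ylmethanol
Product: 26 3-(chloromethyl)furan
Conditions: SOCl2, pyridine, Et2O, 0 °C
Reagents that add atoms: thionyl chloride, ClS(Cl)=O
Why: Chlorination through the chlorosulfite with pyridine as acid scavenger gives the labile furylmethyl chloride, which is taken on at once.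

Step 13
Reactants: 24 (R)-3-hydroxy-3-methyloct-6-yn-1-yl 4-methylbenzenesulfonate; 26 3-(chloromethyl)furan
Product: 28 (S)-1-(furan-3-yl)-4-methylnon-7-yn-4-ol, via Grignard reagent 27 (not isolated)
Conditions: 26, Mg, THF, 0 °C; then 24 (27 in 2.5 equiv), Li2CuCl4 (5 mol %), THF, −78 → 0 °C; aq NH4Cl
Reagents that add atoms: none
Why: Kochi-type copper-catalysed coupling, in which the first equivalent of 27 deprotonates the tertiary hydroxyl and the organocopper species then displaces the primary tosylate by SN2 at low temperature, forming C17–C18 at the exocyclic CH2 of the furylmethyl unit.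

Step 14
Reactants: 28 (S)-1-(furan-3-yl)-4-methylnon-7-yn-4-ol
Product: 30 (4S,7E)-1-(furan-3-yl)-8-iodo-4-methylnon-7-en-4-ol, via alkenylzirconocene 29 (not isolated)
Conditions: Cp2Zr(H)Cl (3.5 equiv), THF, rt → 50 °C; then I2, −78 → 0 °C; aq NaHCO3/Na2S2O3
Reagents that add atoms: iodine, II
Why: Schwartz hydrozirconation is a syn addition that, with excess reagent at 50 °C, equilibrates to the alkenylzirconium carrying the metal on the less hindered methyl-substituted carbon C11, and iodinolysis with retention should then give the E iodide with iodine trans to C13.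

Step 15
Reactants: 15 (Z)-4-methoxy-3-methyl-5-[(S)-2-methylpent-4-enylidene]furan-2(5H)-one; 30 (4S,7E)-1-(furan-3-yl)-8-iodo-4-methylnon-7-en-4-ol
Product: 32 (Z)-5-[(2S,6E,10S)-13-(furan-3-yl)-10-hydroxy-2,6,10-trimethyltridec-6-en-1-ylidene]-4-methoxy-3-methylfuran-2(5H)-one, via alkylborane 31 (not isolated)
Conditions: 15, 9-BBN (1.5 equiv), THF, 0 °C → rt; then 30, PdCl2(dppf) (5 mol %), AsPh3, Cs2CO3, DMF/H2O, rt
Reagents that add atoms: none
Why: B-alkyl Suzuki–Miyaura coupling, in which 9-BBN should add only to the terminal C9=C10 alkene of 15 (the trisubstituted, acceptor-conjugated C5=C6 is inert) and transmetalation of the borate to the alkenylpalladium formed from 30 and zerovalent palladium, then reductive elimination, forges C10–C11 with retention of the E geometry.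

Step 16
Reactants: 32 (Z)-5-[(2S,6E,10S)-13-(furan-3-yl)-10-hydroxy-2,6,10-trimethyltridec-6-en-1-ylidene]-4-methoxy-3-methylfuran-2(5H)-one
Product: 33 (Z)-5-[(2S,6E,10S)-13-(furan-3-yl)-10-hydroxy-2,6,10-trimethyltridec-6-en-1-ylidene]-4-hydroxy-3-methylfuran-2(5H)-one (target)
Conditions: LiCl, DMSO, 55 °C; then cold 0.5 M HCl to pH 3
Reagents that add atoms: none
Why: Chloride attacks the O-methyl group of the vinylogous carbonate by SN2 (Krapcho-type dealkylation) because the tetronate is a good leaving group, and mild acidification should then liberate the tetronic acid without touching the furan, the tertiary alcohol or the alkene geometries.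

**Compound list**
1 | (R)-4-benzyl-3-propionyloxazolidin-2-one | CCC(=O)N1[C@H](Cc2ccccc2)COC1=O | starting material
2 | allyl iodide | C=CCI | starting material
3 | sodium (Z)-enolate of 1 | C/C=C(\[O-])N1[C@H](Cc2ccccc2)COC1=O.[Na+] | intermediate (not isolated)
4 | (R)-4-benzyl-3-[(S)-2-methylpent-4-enoyl]oxazolidin-2-one | C=CC[C@H](C)C(=O)N1[C@H](Cc2ccccc2)COC1=O | intermediate
5 | (S)-2-methylpent-4-en-1-ol | OC[C@@H](C)CC=C | intermediate
6 | (S)-5-iodo-4-methylpent-1-ene | IC[C@@H](C)CC=C | intermediate
7 | dimethyl squarate | COC1=C(OC)C(=O)C1=O | starting material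
8 | lithium 2,3-dimethoxy-1-methyl-4-oxocyclobut-2-en-1-olate | COC1=C(OC)C(C)([O-])C1=O.[Li+] | intermediate (not isolated)
9 | 2,3-dimethoxy-1-methyl-4-oxocyclobut-2-en-1-yl trifluoroacetate | COC1=C(OC)C(C)(OC(=O)C(F)(F)F)C1=O | intermediate (not isolated)
10 | 3-methoxy-4-methylcyclobut-3-ene-1,2-dione | COC1=C(C)C(=O)C1=O | intermediate
11 | [(2R)-2-methylpent-4-en-1-yl]lithium (same spatial arrangement as 6; descriptor changed by ranking only) | [Li]C[C@@H](C)CC=C | intermediate (not isolated)
12 | 4-hydroxy-3-methoxy-2-methyl-4-[(S)-2-methylpent-4-en-1-yl]cyclobut-2-en-1-one (both carbinol epimers) | CC1=C(OC)C(O)(C[C@@H](C)CC=C)C1=O | intermediate (key-step precursor)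
13 | tris(acetato){2-methoxy-3-methyl-1-[(S)-2-methylpent-4-en-1-yl]-4-oxocyclobut-2-en-1-olato}lead | CC1=C(OC)C(O[Pb](OC(C)=O)(OC(C)=O)OC(C)=O)(C[C@@H](C)CC=C)C1=O | intermediate (not isolated)
14 | 5-acetoxy-4-methoxy-3-methyl-5-[(S)-2-methylpent-4-en-1-yl]furan-2(5H)-one (both C5 epimers) | CC1=C(OC)C(OC(C)=O)(C[C@@H](C)CC=C)OC1=O | intermediate (not isolated)
15 | (Z)-4-methoxy-3-methyl-5-[(S)-2-methylpent-4-enylidene]furan-2(5H)-one | CC1=C(OC)/C(=C/[C@@H](C)CC=C)OC1=O | intermediate (key-step product)
16 | (R)-linalool | CC(C)=CCC[C@@](C)(O)C=C | starting material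
17 | secondary ozonide of 16, 3-[(3R)-3-hydroxy-3-methylpent-4-en-1-yl]-5,5-dimethyl-1,2,4-trioxolane | CC1(C)OOC(CC[C@@](C)(O)C=C)O1 | intermediate (not isolated)
18 | (5R)-5-ethenyl-5-methyloxolan-2-ol (both anomers) | OC1CC[C@@](C)(O1)C=C | intermediate
19 | (R)-3-methylhept-1-en-6-yn-3-ol | C#CCC[C@@](C)(O)C=C | intermediate
20 | dilithium salt of 19 (lithium alkoxide and lithium acetylide) | [Li]C#CCC[C@@](C)(O[Li])C=C | intermediate (not isolated)
21 | (R)-3-methyloct-1-en-6-yn-3-ol | CC#CCC[C@@](C)(O)C=C | intermediate
22 | (S)-1-(9-borabicyclo[3.3.1]nonan-9-yl)-3-methyloct-6-yn-3-ol | CC#CCC[C@@](C)(O)CCB1C2CCCC1CCC2 | intermediate (not isolated)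
23 | (R)-3-methyloct-6-yne-1,3-diol | CC#CCC[C@@](C)(O)CCO | intermediate
24 | (R)-3-hydroxy-3-methyloct-6-yn-1-yl 4-methylbenzenesulfonate | CC#CCC[C@@](C)(O)CCOS(=O)(=O)c1ccc(C)cc1 | intermediate
25 | furan-3-ylmethanol | OCc1ccoc1 | starting material
26 | 3-(chloromethyl)furan | ClCc1ccoc1 | intermediate
27 | (furan-3-ylmethyl)magnesium chloride | Cl[Mg]Cc1ccoc1 | intermediate (not isolated)
28 | (S)-1-(furan-3-yl)-4-methylnon-7-yn-4-ol | CC#CCC[C@@](C)(O)CCCc1ccoc1 | intermediate
29 | (E)-alkenylzirconocene chloride from 28, Zr on C11 and the hydroxyl as its Cp2Zr(Cl) alkoxide | C/C(=C\CC[C@@](C)(O[Zr](Cl)(C1C=CC=C1)C1C=CC=C1)CCCc1ccoc1)[Zr](Cl)(C1C=CC=C1)C1C=CC=C1 | intermediate (not isolated)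
30 | (4S,7E)-1-(furan-3-yl)-8-iodo-4-methylnon-7-en-4-ol | C/C(I)=C\CC[C@@](C)(O)CCCc1ccoc1 | intermediate
31 | (Z)-5-[(S)-5-(9-borabicyclo[3.3.1]nonan-9-yl)-2-methylpentylidene]-4-methoxy-3-methylfuran-2(5H)-one | CC1=C(OC)/C(=C/[C@@H](C)CCCB2C3CCCC2CCC3)OC1=O | intermediate (not isolated)
32 | (Z)-5-[(2S,6E,10S)-13-(furan-3-yl)-10-hydroxy-2,6,10-trimethyltridec-6-en-1-ylidene]-4-methoxy-3-methylfuran-2(5H)-one | CC1=C(OC)/C(=C/[C@@H](C)CCC/C(C)=C/CC[C@@](C)(O)CCCc2ccoc2)OC1=O | intermediate
33 | (Z)-5-[(2S,6E,10S)-13-(furan-3-yl)-10-hydroxy-2,6,10-trimethyltridec-6-en-1-ylidene]-4-hydroxy-3-methylfuran-2(5H)-one (CNP0217216.2) | CC1=C(O)/C(=C/[C@@H](C)CCC/C(C)=C/CC[C@@](C)(O)CCCc2ccoc2)OC1=O | target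

**Step count**
Total: 16 steps. Longest linear sequence: 9 steps (16 → 33 through steps 7, 8, 9, 10, 11, 13, 14, 15, 16).

**Steps most likely to fail**

Step 6. The acetoxylactone may not lose acetic acid cleanly, the base used for the elimination may remove the C7 proton of the extended enolate system and erode that centre, or the oxidant may begin to acetoxylate the terminal alkene. Fallback, from 12 back to 15: heating 12 in p-xylene at reflux should open the cyclobutenone electrocyclically to a hydroxyvinylketene that the hydroxyl traps, giving without any oxidant 4-methoxy-3-methyl-5-[(S)-2-methylpent-4-en-1-yl]furan-2(5H)-one F1 (both C5 epimers). Deprotonation at C5 with LiN(i-Pr)2 (THF, −78 °C) and trapping with PhSeBr should give 4-methoxy-3-methyl-5-[(S)-2-methylpent-4-en-1-yl]-5-(phenylselanyl)furan-2(5H)-one F2. Oxidation (H2O2, pyridine, CH2Cl2, 0 °C) and syn elimination of the selenoxide toward C6, the only position with a β-hydrogen, leads to 15; a trace of I2 in light would equilibrate any E isomer to Z.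

Step 13. The furylmethyl Grignard reagent is ambident and may bond through the furan 2-position, it may dimerise while magnesium inserts, and the magnesium alkoxide of 24 may close onto its own tosylate. Fallback, from 24 and 26 back to 28: silylation of 24 (Et3SiOTf, 2,6-lutidine, CH2Cl2, −78 °C) gives (R)-3-methyl-3-(triethylsilyloxy)oct-6-yn-1-yl 4-methylbenzenesulfonate F3. Compound 26 and PhSO2Na in DMF give 3-[(phenylsulfonyl)methyl]furan F4, whose α-sulfonyl carbanion (n-BuLi, THF, −78 → 0 °C) can react only at the exocyclic carbon and should be alkylated by F3 to 3-[(4R)-4-methyl-1-(phenylsulfonyl)-4-(triethylsilyloxy)non-7-yn-1-yl]furan F5. Reductive desulfonylation (Na/Hg amalgam, Na2HPO4, MeOH, −20 °C) gives triethyl{[(4S)-1-(furan-3-yl)-4-methylnon-7-yn-4-yl]oxy}silane F6, and Bu4NF in THF returns 28.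

Step 15. The aqueous base may isomerise or open the ylidene lactone during the coupling, and slow transmetalation may lead to protodeboronation. Fallback, from 15 back to 32: hydroboration with 9-BBN as before, then oxidation with NaBO3, gives (Z)-5-[(S)-5-hydroxy-2-methylpentylidene]-4-methoxy-3-methylfuran-2(5H)-one F7. I2, PPh3 and imidazole convert it into (Z)-5-[(S)-5-iodo-2-methylpentylidene]-4-methoxy-3-methylfuran-2(5H)-one F8. Zinc insertion (Zn dust, LiCl, THF, 40 °C) gives the alkylzinc iodide {(S,Z)-5-[3-methoxy-4-methyl-5-oxofuran-2(5H)-ylidene]-4-methylpentyl}zinc iodide F9, which is coupled with 30 under base-free Negishi conditions (PdCl2(dppf), THF/DMF, rt, excess F9 to cover the free hydroxyl) to give 32.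

**Further compounds**
F1 | step 6 | 4-methoxy-3-methyl-5-[(S)-2-methylpent-4-en-1-yl]furan-2(5H)-one (both C5 epimers) | CC1=C(OC)C(C[C@@H](C)CC=C)OC1=O
F2 | step 6 | 4-methoxy-3-methyl-5-[(S)-2-methylpent-4-en-1-yl]-5-(phenylselanyl)furan-2(5H)-one | CC1=C(OC)C(C[C@@H](C)CC=C)([Se]c2ccccc2)OC1=O
F3 | step 13 | (R)-3-methyl-3-(triethylsilyloxy)oct-6-yn-1-yl 4-methylbenzenesulfonate | CC#CCC[C@@](C)(O[Si](CC)(CC)CC)CCOS(=O)(=O)c1ccc(C)cc1
F4 | step 13 | 3-[(phenylsulfonyl)methyl]furan | O=S(=O)(Cc1ccoc1)c1ccccc1
F5 | step 13 | 3-[(4R)-4-methyl-1-(phenylsulfonyl)-4-(triethylsilyloxy)non-7-yn-1-yl]furan (both C1 epimers) | CC#CCC[C@@](C)(O[Si](CC)(CC)CC)CCC(c1ccoc1)S(=O)(=O)c1ccccc1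
F6 | step 13 | triethyl{[(4S)-1-(furan-3-yl)-4-methylnon-7-yn-4-yl]oxy}silane | CC#CCC[C@@](C)(O[Si](CC)(CC)CC)CCCc1ccoc1
F7 | step 15 | (Z)-5-[(S)-5-hydroxy-2-methylpentylidene]-4-methoxy-3-methylfuran-2(5H)-one | CC1=C(OC)/C(=C/[C@@H](C)CCCO)OC1=O
F8 | step 15 | (Z)-5-[(S)-5-iodo-2-methylpentylidene]-4-methoxy-3-methylfuran-2(5H)-one | CC1=C(OC)/C(=C/[C@@H](C)CCCI)OC1=O
F9 | step 15 | {(S,Z)-5-[3-methoxy-4-methyl-5-oxofuran-2(5H)-ylidene]-4-methylpentyl}zinc iodide | CC1=C(OC)/C(=C/[C@@H](C)CCC[Zn]I)OC1=O
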